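The decalin (labdane numbering) is unzipped across ring A: the C5–C10 ring-fusion bond and the C3–C4 bond are disconnected together, which turns both rings and both quaternary carbons (C4, C10) into an acyclic 2-methyl-enal/diene. The key step, a Lewis-acid-promoted intramolecular Diels–Alder reaction, closes ring B through the C5–C10 bond and ring A through C3–C4 in one operation. It exploits the 1,3-relationship of C4 (CH3/CO2H, from the (E)-enal) and C10 (angular CH3, from the (Z)-methyl of the diene) across H-5; a silyloxy stereocentre at C8 relays absolute configuration. Regiodefined C9 alkylation then brings in a dienyl chain, on which the naphthoquinone is annulated by a quinone Diels–Alder reaction.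

Key step: step 5

Remark: numbering is that of labdanes (C4 carries CH3 and CO2H, C5 and C10 are the ring-fusion carbons, C10 bears the angular CH3, C8 is the methylidene carbon, C9 carries C11; ring A = C1–C5/C10, ring B = C5–C10); compounds 1, 13 and 19 and all reagents named with SMILES are taken as purchasable.

Step 1
Reactants: 1 methyl 4-oxobutanoate
Product: 3 (5S)-5-(prop-2-yn-1-yl)oxolan-2-one, via methyl (4S)-4-hydroxyhept-6-ynoate 2 (not isolated)
Conditions: allenylboronic acid pinacol ester (1.3 equiv), (R)-TRIP [(R)-3,3'-bis(2,4,6-triisopropylphenyl)-1,1'-binaphthyl-2,2'-diyl hydrogen phosphate] (5 mol %), 4 Å molecular sieves, toluene, 0 °C; aqueous work-up; then TsOH (cat.), CH2Cl2, rt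
Reagents that add atoms: allenylboronic acid pinacol ester, C=C=CB1OC(C)(C)C(C)(C)O1
Why: Brønsted-acid-catalysed asymmetric propargylation of an aldehyde by an allenylboronate (SE2' through a six-membered, phosphate-bridged transition state) should give the homopropargylic alcohol, the (R)-acid being expected by analogy with aryl aldehydes to deliver the 4S carbinol (the (S)-acid is used should the sense prove opposite), and the γ-hydroxy ester then lactonises under acid.

Step 2
Reactants: 3 (5S)-5-(prop-2-yn-1-yl)oxolan-2-one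
Product: 5 (5S)-5-[(2E)-2-methylpenta-2,4-dien-1-yl]oxolan-2-one, via alkenylalane 4 (not isolated)
Conditions: AlMe3 (2.5 equiv), Cp2ZrCl2 (0.2 equiv), H2O (1 equiv), CH2Cl2, −25 °C; then vinyl bromide, Pd(PPh3)4 (5 mol %), ZnCl2 (1 equiv), THF, rt
Reagents that add atoms: trimethylaluminium, C[Al](C)C; vinyl bromide, C=CBr
Why: Zirconium-catalysed syn-methylalumination of the terminal alkyne (Negishi carboalumination) places CH3 on the internal carbon and aluminium on the terminus, and cross-coupling of the alkenylalane with vinyl bromide under zerovalent palladium (Negishi coupling) proceeds with retention, which should fix the (E)-trisubstituted diene while the lactone is expected to survive AlMe3 at −25 °C and the stereocentre is untouched.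

Step 3
Reactants: 5 (5S)-5-[(2E)-2-methylpenta-2,4-dien-1-yl]oxolan-2-one
Product: 7 (2E,6S,8E)-6-hydroxy-2,8-dimethylundeca-2,8,10-trienal, via lactol 6 (not isolated)
Conditions: i-Bu2AlH (1.1 equiv), CH2Cl2, −78 °C; Rochelle-salt work-up; crude lactol, Ph3P=C(CH3)CHO (1.5 equiv), toluene, 80 °C
Reagents that add atoms: 2-(triphenylphosphoranylidene)propanal, CC(C=O)=P(c1ccccc1)(c1ccccc1)c1ccccc1
Why: Partial reduction of the γ-lactone stops at the lactol, whose open hydroxy-aldehyde form is trapped by the stabilised formyl ylide in a Wittig reaction that should give the (E)-2-methyl-enal and free the C8 hydroxyl.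

Step 4
Reactants: 7 (2E,6S,8E)-6-hydroxy-2,8-dimethylundeca-2,8,10-trienal
Product: 8 (2E,6S,8E)-2,8-dimethyl-6-[(triethylsilyl)oxy]undeca-2,8,10-trienal
Conditions: Et3SiCl (1.2 equiv), imidazole (2 equiv), CH2Cl2, 0 °C
Reagents that add atoms: chlorotriethylsilane, CC[Si](Cl)(CC)CC
Why: Silylation of the secondary alcohol prevents oxa-Michael closure onto the enal and installs the bulky C8 substituent that steers the cycloaddition of step 5.

Step 5
Reactants: 8 (2E,6S,8E)-2,8-dimethyl-6-[(triethylsilyl)oxy]undeca-2,8,10-trienal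
Product: 9 (1S,4aR,6S,8aS)-1,4a-dimethyl-6-[(triethylsilyl)oxy]-1,2,4a,5,6,7,8,8a-octahydronaphthalene-1-carbaldehyde
Conditions: Me2AlCl (1.2 equiv), CH2Cl2, −78 → −20 °C
Reagents that add atoms: none
Why: Me2AlCl binds the formyl oxygen and the LUMO-lowered (E)-2-methyl-enal adds across the (E)-4-methyl-1,3-diene in a concerted, asynchronous intramolecular [4+2] cycloaddition; the closest known reaction type is the type 1 intramolecular Diels–Alder reaction of 2-methylundeca-2,8,10-trienals under alkylaluminium chloride promotion at low temperature. Ring B is closed through the four-atom tether by formation of the C5–C10 bond (six-membered, chair-like tether) and ring A is closed as the new cyclohexene by the second bond C3–C4, so that both rings and both quaternary carbons arise in one operation. C4 follows from the (E)-geometry of the dienophile (CHO cis to H-5, CH3 trans to it, suprafacial addition), and the trans ring fusion (H-5 anti to the 10-methyl) follows from the endo orientation of the coordinated formyl group combined with the (E)-diene, whose (Z)-methyl becomes the angular methyl. The absolute sense is relayed from C8, because in the chair-like tether the OSiEt3 group stays equatorial, the axial position being syn-axial to the inside methyl on C10. The step needs endo over exo selectivity and cycloaddition without cationic damage to the trisubstituted diene; the aldehyde–aluminium complex at low temperature should secure the first and the proton-scavenging alkylaluminium promoter the second.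

Step 6
Reactants: 9 (1S,4aR,6S,8aS)-1,4a-dimethyl-6-[(triethylsilyl)oxy]-1,2,4a,5,6,7,8,8a-octahydronaphthalene-1-carbaldehyde
Product: 10 (1S,4aS,6S,8aS)-1,4a-dimethyl-6-[(triethylsilyl)oxy]decahydronaphthalene-1-carbaldehyde
Conditions: H2 (1 atm), 10% Pd on carbon, EtOAc, rt
Reagents that add atoms: none
Why: Heterogeneous catalytic hydrogenation saturates the only C=C bond of 9 (C1=C2) without touching the hindered aldehyde or the silyl ether and creates no stereocentre.

Step 7
Reactants: 10 (1S,4aS,6S,8aS)-1,4a-dimethyl-6-[(triethylsilyl)oxy]decahydronaphthalene-1-carbaldehyde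
Product: 11 (1S,4aS,8aS)-1,4a-dimethyl-6-oxodecahydronaphthalene-1-carboxylic acid
Conditions: CrO3, H2SO4, H2O (Jones reagent), acetone, 0 °C → rt
Reagents that add atoms: water, O
Why: Jones oxidation in aqueous acid should cleave the triethylsilyl ether, oxidise the C8 carbinol to the ketone and the neopentyl aldehyde (through its hydrate) to the acid in one operation, and no stereocentre is α to a carbonyl, so none is at risk.

Step 8
Reactants: 11 (1S,4aS,8aS)-1,4a-dimethyl-6-oxodecahydronaphthalene-1-carboxylic acid
Product: 12 (1S,4aS,8aS)-1,4a-dimethyl-6-oxo-1,2,3,4,4a,5,6,8a-octahydronaphthalene-1-carboxylic acid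
Conditions: 2-iodoxybenzoic acid (IBX, 2.5 equiv), DMSO, 75 °C
Reagents that add atoms: none
Why: IBX dehydrogenation of the ketone (enol attack on pentavalent iodine, then elimination) can only give the C6=C7 enone because C10 is quaternary, and this blocks C7 so that C9 becomes the sole kinetically enolisable position for step 11.

Step 9
Reactants: 13 (2E)-3-methylpent-2-en-4-yn-1-ol
Product: 14 (2E)-3-methylpenta-2,4-dien-1-ol
Conditions: Zn dust activated with Cu(OAc)2 and AgNO3, MeOH–H2O, rt
Reagents that add atoms: none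
Why: Activated zinc reduces the conjugated terminal alkyne to the alkene without over-reduction and leaves the (E)-trisubstituted double bond unchanged.

Step 10
Reactants: 14 (2E)-3-methylpenta-2,4-dien-1-ol
Product: 15 (3E)-5-bromo-3-methylpenta-1,3-diene
Conditions: PBr3 (0.4 equiv), Et2O, −10 °C
Reagents that add atoms: phosphorus tribromide, BrP(Br)Br
Why: Conversion of a primary allylic alcohol into the bromide with PBr3 at low temperature, the 3-methylpentadienyl system being symmetric so that an allylic shift would give the same constitution.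

Step 11
Reactants: 12 (1S,4aS,8aS)-1,4a-dimethyl-6-oxo-1,2,3,4,4a,5,6,8a-octahydronaphthalene-1-carboxylic acid; 15 (3E)-5-bromo-3-methylpenta-1,3-diene
Product: 16 (1S,4aR,5R,8aS)-1,4a-dimethyl-5-[(2E)-3-methylpenta-2,4-dien-1-yl]-6-oxo-1,2,3,4,4a,5,6,8a-octahydronaphthalene-1-carboxylic acid (drawn as the C5 epimer expected from attack anti to the angular methyl)
Conditions: LDA (2.2 equiv), THF–DMPU, −78 °C; 15 (1.1 equiv), −78 → −20 °C; aq. HCl
Reagents that add atoms: none
Why: After carboxylate formation the second equivalent of LDA deprotonates kinetically at C9 (α' position, cross-conjugated dienolate) and SN2 alkylation by the allylic bromide forms the C9–C11 bond, attack being expected anti to the axial 10-methyl so that the side chain is axial at this stage and C9 is corrected in step 12.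

Step 12
Reactants: 16 (1S,4aR,5R,8aS)-1,4a-dimethyl-5-[(2E)-3-methylpenta-2,4-dien-1-yl]-6-oxo-1,2,3,4,4a,5,6,8a-octahydronaphthalene-1-carboxylic acid
Product: 17 (1S,4aR,5S,8aS)-1,4a-dimethyl-5-[(2E)-3-methylpenta-2,4-dien-1-yl]-6-oxodecahydronaphthalene-1-carboxylic acid
Conditions: [(Ph3P)CuH]6 (0.7 equiv of hexamer), THF, H2O (5 equiv), rt; then NaOMe (3 equiv), MeOH, rt; aq. HCl
Reagents that add atoms: none
Why: Conjugate reduction of the enone by the copper hydride (1,4-hydride delivery that spares the unactivated diene, the acid consuming one hydride) gives the saturated ketone, and methoxide then equilibrates C9 through the enolate to the equatorial side chain cis to the 10-methyl, the arrangement that persists in 8-oxolabdanes.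

Step 13
Reactants: 17 (1S,4aR,5S,8aS)-1,4a-dimethyl-5-[(2E)-3-methylpenta-2,4-dien-1-yl]-6-oxodecahydronaphthalene-1-carboxylic acid
Product: 18 (1S,4aS,5R,8aS)-1,4a-dimethyl-6-methylidene-5-[(2E)-3-methylpenta-2,4-dien-1-yl]decahydronaphthalene-1-carboxylic acid
Conditions: Ph3PCH3Br (4 equiv), KOtBu (4 equiv), THF, rt → 50 °C; aq. HCl
Reagents that add atoms: methyltriphenylphosphonium bromide, C[P+](c1ccccc1)(c1ccccc1)c1ccccc1.[Br-]
Why: Wittig methylenation of the hindered C8 ketone with excess ylide (the first equivalent is taken by the acid) should give the exocyclic alkene, and since C9 already has its thermodynamic configuration the basic medium cannot degrade it.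

Step 14
Reactants: 19 3-methoxy-2-methylphenol
Product: 20 2-methoxy-3-methylcyclohexa-2,5-diene-1,4-dione
Conditions: (KSO3)2NO (Fremy's salt, 2.2 equiv), KH2PO4 buffer, H2O–acetone, rt
Reagents that add atoms: potassium nitrosodisulfonate, [K+].[K+].[O-]S(=O)(=O)N([O])S(=O)(=O)[O-]
Why: Oxidation of a phenol with a free para position to the para-quinone by Fremy's salt (Teuber reaction).

Step 15
Reactants: 18 (1S,4aS,5R,8aS)-1,4a-dimethyl-6-methylidene-5-[(2E)-3-methylpenta-2,4-dien-1-yl]decahydronaphthalene-1-carboxylic acid; 20 2-methoxy-3-methylcyclohexa-2,5-diene-1,4-dione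
Product: 22 (1S,4aS,5R,8aS)-5-[(3-methoxy-2,6-dimethyl-1,4-dioxo-1,4-dihydronaphthalen-5-yl)methyl]-1,4a-dimethyl-6-methylidenedecahydronaphthalene-1-carboxylic acid, via cycloadduct 21 (not isolated)
Conditions: toluene, 90 °C; then activated MnO2 (10 equiv), Et3N (cat.), CH2Cl2–toluene, rt → 50 °C; chromatography to remove any regioisomer
Reagents that add atoms: none
Why: Intermolecular Diels–Alder reaction of the 1,2-disubstituted (E)-diene with the unsubstituted C=C of the quinone, in which the carbonyl flanked by C–OCH3 (not deactivated as a vinylogous ester) is expected to direct the CH2-bearing diene terminus to its α-carbon (ortho rule), followed by enolisation and MnO2 dehydrogenation to the naphthoquinone, which erases the three transient stereocentres.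

Step 16
Reactants: 22 (1S,4aS,5R,8aS)-5-[(3-methoxy-2,6-dimethyl-1,4-dioxo-1,4-dihydronaphthalen-5-yl)methyl]-1,4a-dimethyl-6-methylidenedecahydronaphthalene-1-carboxylic acid
Product: 23 (1S,4aS,5R,8aS)-5-[(3-hydroxy-2,6-dimethyl-1,4-dioxo-1,4-dihydronaphthalen-5-yl)methyl]-1,4a-dimethyl-6-methylidenedecahydronaphthalene-1-carboxylic acid
Conditions: NaOH (1 M aq.), MeOH, rt → 45 °C; then aq. HCl
Reagents that add atoms: sodium hydroxide, [Na+].[OH-]
Why: Addition–elimination of hydroxide at the methoxy-bearing carbon of the 2-methoxy-1,4-naphthoquinone (vinylogous ester hydrolysis) should give the hydroxyquinone after acidification, the tertiary acid and the exocyclic alkene being inert.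

Compound list
1 | methyl 4-oxobutanoate | COC(=O)CCC=O | starting material
2 | methyl (4S)-4-hydroxyhept-6-ynoate | C#CC[C@@H](O)CCC(=O)OC | intermediate
3 | (5S)-5-(prop-2-yn-1-yl)oxolan-2-one | C#CC[C@@H]1CCC(=O)O1 | intermediate
4 | dimethyl{(1E)-2-methyl-3-[(2S)-5-oxooxolan-2-yl]prop-1-en-1-yl}aluminium (alkenylalane) | C[Al](C)/C=C(\C)C[C@@H]1CCC(=O)O1 | intermediate
5 | (5S)-5-[(2E)-2-methylpenta-2,4-dien-1-yl]oxolan-2-one | C=C/C=C(\C)C[C@@H]1CCC(=O)O1 | intermediate
6 | (5S)-5-[(2E)-2-methylpenta-2,4-dien-1-yl]oxolan-2-ol (lactol, both anomers) | C=C/C=C(\C)C[C@@H]1CCC(O)O1 | intermediate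
7 | (2E,6S,8E)-6-hydroxy-2,8-dimethylundeca-2,8,10-trienal | O=C/C(C)=C/CC[C@H](O)C/C(C)=C/C=C | intermediate
8 | (2E,6S,8E)-2,8-dimethyl-6-[(triethylsilyl)oxy]undeca-2,8,10-trienal | O=C/C(C)=C/CC[C@H](O[Si](CC)(CC)CC)C/C(C)=C/C=C | intermediate
9 | (1S,4aR,6S,8aS)-1,4a-dimethyl-6-[(triethylsilyl)oxy]-1,2,4a,5,6,7,8,8a-octahydronaphthalene-1-carbaldehyde (trans-fused; CHO cis to H-8a; OSiEt3 equatorial) | CC[Si](CC)(CC)O[C@H]1CC[C@H]2[C@@](C)(C=CC[C@]2(C)C=O)C1 | intermediate
10 | (1S,4aS,6S,8aS)-1,4a-dimethyl-6-[(triethylsilyl)oxy]decahydronaphthalene-1-carbaldehyde | CC[Si](CC)(CC)O[C@H]1CC[C@H]2[C@@](C)(CCC[C@]2(C)C=O)C1 | intermediate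
11 | (1S,4aS,8aS)-1,4a-dimethyl-6-oxodecahydronaphthalene-1-carboxylic acid | O=C1CC[C@H]2[C@@](C)(CCC[C@]2(C)C(=O)O)C1 | intermediate
12 | (1S,4aS,8aS)-1,4a-dimethyl-6-oxo-1,2,3,4,4a,5,6,8a-octahydronaphthalene-1-carboxylic acid | O=C1C=C[C@H]2[C@@](C)(CCC[C@]2(C)C(=O)O)C1 | intermediate
13 | (2E)-3-methylpent-2-en-4-yn-1-ol | C#C/C(C)=C/CO | starting material
14 | (2E)-3-methylpenta-2,4-dien-1-ol | C=C/C(C)=C/CO | intermediate
15 | (3E)-5-bromo-3-methylpenta-1,3-diene | C=C/C(C)=C/CBr | intermediate
16 | (1S,4aR,5R,8aS)-1,4a-dimethyl-5-[(2E)-3-methylpenta-2,4-dien-1-yl]-6-oxo-1,2,3,4,4a,5,6,8a-octahydronaphthalene-1-carboxylic acid (side chain axial, trans to the 4a-methyl; C5 is equilibrated in step 12) | O=C1C=C[C@H]2[C@@](C)(CCC[C@]2(C)C(=O)O)[C@H]1C/C=C(\C)C=C | intermediate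
17 | (1S,4aR,5S,8aS)-1,4a-dimethyl-5-[(2E)-3-methylpenta-2,4-dien-1-yl]-6-oxodecahydronaphthalene-1-carboxylic acid (side chain equatorial, cis to the 4a-methyl) | O=C1CC[C@H]2[C@@](C)(CCC[C@]2(C)C(=O)O)[C@@H]1C/C=C(\C)C=C | intermediate
18 | (1S,4aS,5R,8aS)-1,4a-dimethyl-6-methylidene-5-[(2E)-3-methylpenta-2,4-dien-1-yl]decahydronaphthalene-1-carboxylic acid | C=C1CC[C@H]2[C@@](C)(CCC[C@]2(C)C(=O)O)[C@@H]1C/C=C(\C)C=C | intermediate
19 | 3-methoxy-2-methylphenol | COc1cccc(O)c1C | starting material
20 | 2-methoxy-3-methylcyclohexa-2,5-diene-1,4-dione | COC1=C(C)C(=O)C=CC1=O | intermediate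
21 | (1S,4aS,5R,8aS)-5-[(3-methoxy-2,6-dimethyl-1,4-dioxo-1,4,4a,5,8,8a-hexahydronaphthalen-5-yl)methyl]-1,4a-dimethyl-6-methylidenedecahydronaphthalene-1-carboxylic acid (cycloadduct; mixture at the three new centres, which are lost on aromatisation) | C=C1CC[C@H]2[C@@](C)(CCC[C@]2(C)C(=O)O)[C@@H]1CC1C(C)=CCC2C1C(=O)C(OC)=C(C)C2=O | intermediate
22 | (1S,4aS,5R,8aS)-5-[(3-methoxy-2,6-dimethyl-1,4-dioxo-1,4-dihydronaphthalen-5-yl)methyl]-1,4a-dimethyl-6-methylidenedecahydronaphthalene-1-carboxylic acid | C=C1CC[C@H]2[C@@](C)(CCC[C@]2(C)C(=O)O)[C@@H]1Cc1c(C)ccc2c1C(=O)C(OC)=C(C)C2=O | intermediate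
23 | (1S,4aS,5R,8aS)-5-[(3-hydroxy-2,6-dimethyl-1,4-dioxo-1,4-dihydronaphthalen-5-yl)methyl]-1,4a-dimethyl-6-methylidenedecahydronaphthalene-1-carboxylic acid (CNP0259461.3) | C=C1CC[C@H]2[C@@](C)(CCC[C@]2(C)C(=O)O)[C@@H]1Cc1c(C)ccc2c1C(=O)C(O)=C(C)C2=O | target

Total step count: 16. Longest linear sequence: 13 steps (steps 1–8, 11–13, 15 and 16, from methyl 4-oxobutanoate).

Steps most likely to fail

1. Step 5 (key step). The cycloaddition joins a trisubstituted dienophile to a diene terminus that carries two substituents and may be slow, so that exo (cis-fused) closure, or Lewis-acid-induced isomerisation and oligomerisation of the diene, could outrun it. The fallback is an ionic Diels–Alder reaction and sets out from 8. Acetalisation with 1,2-bis(trimethylsilyloxy)ethane and catalytic TMSOTf in CH2Cl2 at −78 °C should give the dioxolane 2-[(2E,6S,8E)-8-methyl-6-[(triethylsilyl)oxy]undeca-2,8,10-trien-2-yl]-1,3-dioxolane F1. Catalytic TfOH at −78 °C ionises F1 to the alkenyl dioxolanylium (allyl cation) dienophile, which is far more reactive than the neutral enal and should close both rings to the adduct 2-[(1S,4aR,6S,8aS)-1,4a-dimethyl-6-[(triethylsilyl)oxy]-1,2,4a,5,6,7,8,8a-octahydronaphthalen-1-yl]-1,3-dioxolane F2. Mild aqueous acid (pyridinium tosylate, wet acetone) returns the route at 9.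

2. Step 12. The base equilibration may stop at an unfavourable axial/equatorial ratio at C9, since the equatorial chain is gauche to both substituents on C10. The fallback replaces thermodynamic by kinetic control and sets out from 16. LDA (2.2 equiv, THF, −78 °C) regenerates the C8–C9 dienolate, now fully substituted at C9. Quenching at −78 °C with a hindered phenol should deliver the proton anti to the angular methyl and give (1S,4aR,5S,8aS)-1,4a-dimethyl-5-[(2E)-3-methylpenta-2,4-dien-1-yl]-6-oxo-1,2,3,4,4a,5,6,8a-octahydronaphthalene-1-carboxylic acid F3. Copper hydride reduction without the methoxide treatment then rejoins the route at 17.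

3. Step 15. The regioselectivity of the quinone cycloaddition may be poor, because the 2-methyl group of the diene opposes the directing effect of the 1-alkyl group and both carbonyls of 20 activate the dienophile. The fallback uses a quinone monoketal with a single directing carbonyl and sets out from 18. Commercial 2,4-dimethoxy-3-methylbenzaldehyde is converted by Dakin oxidation into 2,4-dimethoxy-3-methylphenol F4. PhI(OAc)2 in MeOH should give 2,4,4-trimethoxy-3-methylcyclohexa-2,5-dien-1-one F5. Cycloaddition of F5 with 18 (toluene, 110 °C) should give the ketal adduct (1S,4aS,5R,8aS)-5-[(3,4,4-trimethoxy-2,6-dimethyl-1-oxo-1,4,4a,5,8,8a-hexahydronaphthalen-5-yl)methyl... in short the 4,4-dimethyl ketal of 21, F6. Dilute aqueous acid unmasks the dione and rejoins the route at 21, which is dehydrogenated with MnO2 as in step 15.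

Further compounds
F1 | step 5 | 2-[(2E,6S,8E)-8-methyl-6-[(triethylsilyl)oxy]undeca-2,8,10-trien-2-yl]-1,3-dioxolane | C=C/C=C(\C)C[C@H](CC/C=C(\C)C1OCCO1)O[Si](CC)(CC)CC
F2 | step 5 | 2-[(1S,4aR,6S,8aS)-1,4a-dimethyl-6-[(triethylsilyl)oxy]-1,2,4a,5,6,7,8,8a-octahydronaphthalen-1-yl]-1,3-dioxolane | CC[Si](CC)(CC)O[C@H]1CC[C@H]2[C@@](C)(C=CC[C@]2(C)C3OCCO3)C1
F3 | step 12 | (1S,4aR,5S,8aS)-1,4a-dimethyl-5-[(2E)-3-methylpenta-2,4-dien-1-yl]-6-oxo-1,2,3,4,4a,5,6,8a-octahydronaphthalene-1-carboxylic acid | O=C1C=C[C@H]2[C@@](C)(CCC[C@]2(C)C(=O)O)[C@@H]1C/C=C(\C)C=C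
F4 | step 15 | 2,4-dimethoxy-3-methylphenol | COc1ccc(O)c(OC)c1C
F5 | step 15 | 2,4,4-trimethoxy-3-methylcyclohexa-2,5-dien-1-one | COC1=C(C)C(OC)(OC)C=CC1=O
F6 | step 15 | 4,4-dimethyl ketal of cycloadduct 21 (C4 of the hexahydronaphthalenedione unit carries two OCH3 groups) | C=C1CC[C@H]2[C@@](C)(CCC[C@]2(C)C(=O)O)[C@@H]1CC1C(C)=CCC2C1C(=O)C(OC)=C(C)C2(OC)OC
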